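**Retrosynthetic overview**
- The lactol ring is the closed form of a 2-(3-acyloxy-2-oxobutan-2-yl)benzoic acid; it is closed last by acid unmasking of a dioxolane and a tert-butyl ester.
- Both benzene rings are cut to an alkynoate plus a 1-methoxy-1-silyloxy-1,3-diene (Diels–Alder/aromatisation): the acyl ring from a but-2-ynoate ester and a 1,3-bis(silyloxy)pentadiene, the core ring from a tert-butyl ynoate and a 1,3-dimethoxy-1-silyloxypentadiene.
- Ring order, all in the final flask: acyl arene, then core arene, then lactol.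
- The bis-ynoate comes from one terminal alkyne by C-tert-butoxycarbonylation and O-acylation with but-2-ynoic acid.
- C4 comes from (R)-but-3-yn-2-ol by Marshall Pd/Zn propargylation of a silyloxyacetaldehyde (net inversion); the new carbinol is oxidised and masked as a ketal.

Assumption: the 3R hemiketal centre is the thermodynamically favoured anomer (3-OH axial, trans to the pseudo-axial 4-CH3), so it is set by lactol equilibration once C4 is fixed.
Assumption: compound numbers follow first appearance in the numbered steps; the overview uses names only.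

**Route**

Step 1
Reactants: 1 (R)-but-3-yn-2-ol
Product: 2 (R)-but-3-yn-2-yl methanesulfonate
Conditions: MsCl, Et3N, CH2Cl2, −78 → 0 °C
Reagents that add atoms: methanesulfonyl chloride, CS(=O)(=O)Cl
Why: O-sulfonylation (mesylate formation) touches only the O–H bond, so the purchased R centre is retained and becomes a propargylic leaving group for Pd(0).

Step 2
Reactants: 2 (R)-but-3-yn-2-yl methanesulfonate; 3 (tert-butyldimethylsilyloxy)acetaldehyde
Product: 5 (2S,3S)-1-[(tert-butyldimethylsilyl)oxy]-3-methylpent-4-yn-2-ol, via allenylzinc 4 (not isolated)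
Conditions: Pd(OAc)2 (5 mol %), PPh3 (5 mol %), Et2Zn (3 equiv), THF, −78 → −20 °C; aq NH4Cl
Reagents that add atoms: none
Why: Marshall–Tamaru propargylation (Pd(0)/Et2Zn umpolung): anti-SN2′ oxidative addition, Pd→Zn exchange with retention to the (P)-allenylzinc and cyclic SE2′ addition to the aldehyde replace C–OMs by C–C with net inversion, which sets the methyl-bearing carbon (future C4) as S by chirality transfer from 1; the anti (2S) carbinol is erased in step 3, so its diastereomer ratio does not matter.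

Step 3
Reactants: 5 (2S,3S)-1-[(tert-butyldimethylsilyl)oxy]-3-methylpent-4-yn-2-ol
Product: 6 (3S)-1-[(tert-butyldimethylsilyl)oxy]-3-methylpent-4-yn-2-one
Conditions: Dess–Martin periodinane, NaHCO3, CH2Cl2, 0 °C → rt
Reagents that add atoms: none
Why: Dess–Martin oxidation is neutral and fast, so the ketone forms without enolising the α-stereocentre or isomerising the β,γ-alkyne to an allene.

Step 4
Reactants: 6 (3S)-1-[(tert-butyldimethylsilyl)oxy]-3-methylpent-4-yn-2-one
Product: 7 2-[(2S)-but-3-yn-2-yl]-2-{[(tert-butyldimethylsilyl)oxy]methyl}-1,3-dioxolane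
Conditions: TMSOCH2CH2OTMS, TMSOTf (5 mol %), CH2Cl2, −78 → −20 °C; pyridine quench
Reagents that add atoms: 1,2-bis(trimethylsilyloxy)ethane, C[Si](C)(C)OCCO[Si](C)(C)C
Why: Noyori acetalisation runs under aprotic, low-temperature Lewis-acid catalysis that does not epimerise α-centres, and the dioxolane removes the carbonyl that would make the propargylic C–H acidic once the ynoate is in place.

Step 5
Reactants: 7 2-[(2S)-but-3-yn-2-yl]-2-{[(tert-butyldimethylsilyl)oxy]methyl}-1,3-dioxolane
Product: 9 tert-butyl (4S)-4-(2-{[(tert-butyldimethylsilyl)oxy]methyl}-1,3-dioxolan-2-yl)pent-2-ynoate, via lithium acetylide 8 (not isolated)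
Conditions: n-BuLi, THF, −78 °C; Boc2O, −78 → −40 °C; aq NH4Cl at −78 °C
Reagents that add atoms: di-tert-butyl dicarbonate, CC(C)(C)OC(=O)OC(=O)OC(C)(C)C
Why: Acetylide C-acylation (alkoxycarbonylation with Boc2O) converts the only acidic C–H into the tert-butyl ynoate, and the cold quench avoids alkoxide-induced alkyne–allene isomerisation at C4.

Step 6
Reactants: 9 tert-butyl (4S)-4-(2-{[(tert-butyldimethylsilyl)oxy]methyl}-1,3-dioxolan-2-yl)pent-2-ynoate
Product: 10 tert-butyl (4S)-4-[2-(hydroxymethyl)-1,3-dioxolan-2-yl]pent-2-ynoate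
Conditions: HF·pyridine, pyridine, THF, 0 °C → rt
Reagents that add atoms: none
Why: Buffered fluoride desilylation removes the primary TBS ether while the dioxolane, the tert-butyl ester and the base-sensitive ynoate are untouched.

Step 7
Reactants: 10 tert-butyl (4S)-4-[2-(hydroxymethyl)-1,3-dioxolan-2-yl]pent-2-ynoate; 11 but-2-ynoic acid
Product: 12 tert-butyl (4S)-4-{2-[(but-2-ynoyloxy)methyl]-1,3-dioxolan-2-yl}pent-2-ynoate
Conditions: DIC, DMAP (5 mol %), CH2Cl2, 0 °C
Reagents that add atoms: none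
Why: Steglich esterification acylates the single free (primary) hydroxyl, and low temperature with little DMAP keeps both alkynoates from isomerising.

Step 8
Reactants: 13 methyl 3-oxopentanoate
Product: 15 (1Z,3Z)-1-methoxy-1,3-bis(trimethylsilyloxy)penta-1,3-diene, via silyl enol ether 14 (not isolated)
Conditions: TMSOTf (2.2 equiv), Et3N (2.6 equiv), Et2O, 0 °C → rt
Reagents that add atoms: trimethylsilyl trifluoromethanesulfonate, C[Si](C)(C)OS(=O)(=O)C(F)(F)F
Why: Simchen soft enolisation silylates the β-keto ester twice, first at the ketone oxygen and then, after γ-deprotonation of the silyl-activated ester, at the ester oxygen, giving the Chan-type 1,3-bis(silyloxy)diene with the terminal methyl cis to 3-OTMS (the geometry that can reach s-cis).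

Step 9
Reactants: 13 methyl 3-oxopentanoate
Product: 17 methyl (E)-3-methoxypent-2-enoate, via dimethyl ketal 16 (not isolated)
Conditions: HC(OMe)3, H2SO4 (cat.), rt; then distil (−MeOH)
Reagents that add atoms: trimethyl orthoformate, COC(OC)OC
Why: Acid-catalysed ketalisation followed by thermal elimination of methanol (enol ether formation) gives the conjugated E-enol ether, with the ethyl group cis to the ester as needed for the next deprotonation.

Step 10
Reactants: 17 methyl (E)-3-methoxypent-2-enoate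
Product: 19 (1Z,3Z)-1,3-dimethoxy-1-(trimethylsilyloxy)penta-1,3-diene, via lithium dienolate 18 (not isolated)
Conditions: LDA, THF, −78 °C; TMSCl, −78 °C → rt
Reagents that add atoms: chlorotrimethylsilane, C[Si](C)(C)Cl
Why: Carbonyl-directed kinetic γ-deprotonation and O-silylation of the dienolate is the standard route to Brassard-type vinylketene acetals; the terminal methyl ends cis to 3-OMe.

Step 11
Reactants: 12 tert-butyl (4S)-4-{2-[(but-2-ynoyloxy)methyl]-1,3-dioxolan-2-yl}pent-2-ynoate; 15 (1Z,3Z)-1-methoxy-1,3-bis(trimethylsilyloxy)penta-1,3-diene; 19 (1Z,3Z)-1,3-dimethoxy-1-(trimethylsilyloxy)penta-1,3-diene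
Product: 25 [(3R,4S)-3,8-dihydroxy-6-methoxy-4,5-dimethyl-1-oxo-3,4-dihydro-1H-isochromen-3-yl]methyl 2,4-dihydroxy-5,6-dimethylbenzoate, via first cycloadduct 20 (not isolated), via monoarene 21 (not isolated), via second cycloadduct 22 (not isolated), via bisarene 23 (not isolated), via keto acid 24 (not isolated)
Conditions: (i) 15 (2.2 equiv), PhMe, 120 °C, sealed tube; volatiles off in vacuo; (ii) 19 (6 equiv, portions), PhMe, 150 °C; (iii) TFA/CH2Cl2/H2O (10:10:1), rt
Reagents that add atoms: water, O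
Why: Proposed new method: one-pot sequential double Diels–Alder/aromatisation benzannulation followed by global acidolysis; the closest known reaction type is the thermal cycloaddition of Chan/Brassard 1-methoxy-1-silyloxydienes to alkynoates (diene C4 bonds to the ynoate β-carbon, the ketene-acetal carbon ends ortho to the ester, aromatisation by 1,4-loss of methanol), and the untested element is doing it twice on one bis-ynoate, where the unhindered but-2-ynoate is expected to react first with the more electron-rich 15 and the neopentyl-flanked tert-butyl ynoate only under forcing with 19; aqueous TFA then removes three TMS groups, the tert-butyl ester and the dioxolane so that keto acid 24 closes to the six-membered lactol, C4 (S) being carried unchanged from step 2 and C3 settling as 3R under thermodynamic (anomeric) control.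

**Compound list**

1 | (R)-but-3-yn-2-ol | C#C[C@@H](C)O | starting material
2 | (R)-but-3-yn-2-yl methanesulfonate | C#C[C@@H](C)OS(C)(=O)=O | intermediate
3 | (tert-butyldimethylsilyloxy)acetaldehyde | O=CCO[Si](C)(C)C(C)(C)C | starting material
4 | ethyl[(P)-buta-1,2-dien-1-yl]zinc | CC[Zn]C([H])=[C@@]=C([H])C | intermediate
5 | (2S,3S)-1-[(tert-butyldimethylsilyl)oxy]-3-methylpent-4-yn-2-ol | C#C[C@H](C)[C@H](O)CO[Si](C)(C)C(C)(C)C | intermediate
6 | (3S)-1-[(tert-butyldimethylsilyl)oxy]-3-methylpent-4-yn-2-one | C#C[C@H](C)C(=O)CO[Si](C)(C)C(C)(C)C | intermediate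
7 | 2-[(2S)-but-3-yn-2-yl]-2-{[(tert-butyldimethylsilyl)oxy]methyl}-1,3-dioxolane | C#C[C@H](C)C1(CO[Si](C)(C)C(C)(C)C)OCCO1 | intermediate
8 | lithium acetylide of 7 | [Li]C#C[C@H](C)C1(CO[Si](C)(C)C(C)(C)C)OCCO1 | intermediate
9 | tert-butyl (4S)-4-(2-{[(tert-butyldimethylsilyl)oxy]methyl}-1,3-dioxolan-2-yl)pent-2-ynoate | CC(C)(C)OC(=O)C#C[C@H](C)C1(CO[Si](C)(C)C(C)(C)C)OCCO1 | intermediate
10 | tert-butyl (4S)-4-[2-(hydroxymethyl)-1,3-dioxolan-2-yl]pent-2-ynoate | CC(C)(C)OC(=O)C#C[C@H](C)C1(CO)OCCO1 | intermediate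
11 | but-2-ynoic acid | CC#CC(=O)O | starting material
12 | tert-butyl (4S)-4-{2-[(but-2-ynoyloxy)methyl]-1,3-dioxolan-2-yl}pent-2-ynoate | CC(C)(C)OC(=O)C#C[C@H](C)C1(COC(=O)C#CC)OCCO1 | intermediate
13 | methyl 3-oxopentanoate | CCC(=O)CC(=O)OC | starting material
14 | methyl (E)-3-(trimethylsilyloxy)pent-2-enoate (E drawn; an E/Z mixture is acceptable) | CC/C(O[Si](C)(C)C)=C\C(=O)OC | intermediate
15 | (1Z,3Z)-1-methoxy-1,3-bis(trimethylsilyloxy)penta-1,3-diene | C/C=C(\O[Si](C)(C)C)/C=C(/OC)O[Si](C)(C)C | intermediate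
16 | methyl 3,3-dimethoxypentanoate | CCC(OC)(OC)CC(=O)OC | intermediate
17 | methyl (E)-3-methoxypent-2-enoate | CC/C(OC)=C\C(=O)OC | intermediate
18 | lithium (1E,3Z)-1,3-dimethoxypenta-1,3-dien-1-olate | C/C=C(\OC)/C=C(/OC)O[Li] | intermediate
19 | (1Z,3Z)-1,3-dimethoxy-1-(trimethylsilyloxy)penta-1,3-diene | C/C=C(\OC)/C=C(/OC)O[Si](C)(C)C | intermediate
20 | {2-[(2S)-5-tert-butoxy-5-oxopent-3-yn-2-yl]-1,3-dioxolan-2-yl}methyl 6-methoxy-2,3-dimethyl-4,6-bis(trimethylsilyloxy)cyclohexa-1,4-diene-1-carboxylate (ring C3/C6 epimer mixture) | CC(C)(C)OC(=O)C#C[C@H](C)C1(COC(=O)C2=C(C)C(C)C(O[Si](C)(C)C)=CC2(OC)O[Si](C)(C)C)OCCO1 | intermediate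
21 | {2-[(2S)-5-tert-butoxy-5-oxopent-3-yn-2-yl]-1,3-dioxolan-2-yl}methyl 5,6-dimethyl-2,4-bis(trimethylsilyloxy)benzoate | CC(C)(C)OC(=O)C#C[C@H](C)C1(COC(=O)c2c(C)c(C)c(O[Si](C)(C)C)cc2O[Si](C)(C)C)OCCO1 | intermediate
22 | tert-butyl 2-[(1S)-1-(2-{[5,6-dimethyl-2,4-bis(trimethylsilyloxy)benzoyloxy]methyl}-1,3-dioxolan-2-yl)ethyl]-4,6-dimethoxy-3-methyl-6-(trimethylsilyloxy)cyclohexa-1,4-diene-1-carboxylate (ring C3/C6 epimer mixture) | CC(C)(C)OC(=O)C3=C([C@H](C)C1(COC(=O)c2c(C)c(C)c(O[Si](C)(C)C)cc2O[Si](C)(C)C)OCCO1)C(C)C(OC)=CC3(OC)O[Si](C)(C)C | intermediate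
23 | tert-butyl 2-[(1S)-1-(2-{[5,6-dimethyl-2,4-bis(trimethylsilyloxy)benzoyloxy]methyl}-1,3-dioxolan-2-yl)ethyl]-4-methoxy-3-methyl-6-(trimethylsilyloxy)benzoate | CC(C)(C)OC(=O)c3c(O[Si](C)(C)C)cc(OC)c(C)c3[C@H](C)C1(COC(=O)c2c(C)c(C)c(O[Si](C)(C)C)cc2O[Si](C)(C)C)OCCO1 | intermediate
24 | 2-[(2S)-4-(2,4-dihydroxy-5,6-dimethylbenzoyloxy)-3-oxobutan-2-yl]-6-hydroxy-4-methoxy-3-methylbenzoic acid | COc1cc(O)c(C(=O)O)c(c1C)[C@H](C)C(=O)COC(=O)c1c(O)cc(O)c(C)c1C | intermediate
25 | [(3R,4S)-3,8-dihydroxy-6-methoxy-4,5-dimethyl-1-oxo-3,4-dihydro-1H-isochromen-3-yl]methyl 2,4-dihydroxy-5,6-dimethylbenzoate (CNP0072952.2) | COc1cc(O)c2c(c1C)[C@H](C)[C@](O)(COC(=O)c1c(O)cc(O)c(C)c1C)OC2=O | target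

**Step count**

Total steps: 11. Longest linear sequence: 8 (steps 1–7, then 11).

**Three steps most likely to fail**

Step 11. The tert-butyl ynoate carries a branched, ketal-flanked β-substituent and must react with an acyclic, terminally methylated diene; the two ynoates must also be told apart in one pot, and prolonged acid could dehydrate the lactol. The fallback sets out from 9 and comes back at 25. It inverts the order of ring construction and decouples the two annulations, so the demanding one runs on the simple mono-ynoate, where it can be forced with no second ynoate to discriminate. 9 is heated neat with excess 19 (150 °C) and gives, through tert-butyl 2-[(1S)-1-(2-{[(tert-butyldimethylsilyl)oxy]methyl}-1,3-dioxolan-2-yl)ethyl]-4,6-dimethoxy-3-methyl-6-(trimethylsilyloxy)cyclohexa-1,4-diene-1-carboxylate F1, the aryl silyl ether tert-butyl 2-[(1S)-1-(2-{[(tert-butyldimethylsilyl)oxy]methyl}-1,3-dioxolan-2-yl)ethyl]-4-methoxy-3-methyl-6-(trimethylsilyloxy)benzoate F2. Aqueous TFA converts crude F2, through 6-hydroxy-2-[(2S)-4-hydroxy-3-oxobutan-2-yl]-4-methoxy-3-methylbenzoic acid F3, into the lactol diol (3R,4S)-3,8-dihydroxy-3-(hydroxymethyl)-6-methoxy-4,5-dimethylisochroman-1-one F4. The primary hydroxyl of F4 is esterified with 11 (DIC, cat. DMAP, −20 °C) to give [(3R,4S)-3,8-dihydroxy-6-methoxy-4,5-dimethyl-1-oxoisochroman-3-yl]methyl but-2-ynoate F5. F5 is silylated with BSA to its 3,8-bis(trimethylsilyl) ether F6 and heated with 15 (120 °C), which gives, through the cyclohexa-1,4-diene adduct of F6 and 15 F7, the tetrakis(trimethylsilyl) ether of 25 F8. Dilute aqueous HCl in THF then gives 25.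

Step 5. tert-Butoxide released from Boc2O can isomerise the new ynoate to the allenoate, which would destroy C4. The fallback sets out from 7 and comes back at 9. Acetylide 8 is carboxylated with CO2 instead of Boc2O, so no alkoxide is formed; cold acidification to pH 3 gives (4S)-4-(2-{[(tert-butyldimethylsilyl)oxy]methyl}-1,3-dioxolan-2-yl)pent-2-ynoic acid F9. The ester is then made by O-alkylation of the acid with O-tert-butyl-N,N′-diisopropylisourea (CH2Cl2, rt, neutral), giving 9.

Step 8. The one-pot double silylation may stop at 14 or give C-silylated and geometric mixtures, and the purity of 15 decides the selectivity of step 11. The fallback sets out from 13 and comes back at 15. It is the two-stage Chan–Molander route: 13 is O-silylated with TMSCl/Et3N and silyl enol ether 14 is isolated by distillation. LDA (THF, −78 °C) then gives by kinetic γ-deprotonation lithium (1E,3Z)-1-methoxy-3-(trimethylsilyloxy)penta-1,3-dien-1-olate F10, which is O-silylated with TMSCl to give 15.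

**Further compounds**

F1 | step 11 | tert-butyl 2-[(1S)-1-(2-{[(tert-butyldimethylsilyl)oxy]methyl}-1,3-dioxolan-2-yl)ethyl]-4,6-dimethoxy-3-methyl-6-(trimethylsilyloxy)cyclohexa-1,4-diene-1-carboxylate | CC(C)(C)OC(=O)C3=C([C@H](C)C1(CO[Si](C)(C)C(C)(C)C)OCCO1)C(C)C(OC)=CC3(OC)O[Si](C)(C)C
F2 | step 11 | tert-butyl 2-[(1S)-1-(2-{[(tert-butyldimethylsilyl)oxy]methyl}-1,3-dioxolan-2-yl)ethyl]-4-methoxy-3-methyl-6-(trimethylsilyloxy)benzoate | CC(C)(C)OC(=O)c1c(O[Si](C)(C)C)cc(OC)c(C)c1[C@H](C)C2(CO[Si](C)(C)C(C)(C)C)OCCO2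
F3 | step 11 | 6-hydroxy-2-[(2S)-4-hydroxy-3-oxobutan-2-yl]-4-methoxy-3-methylbenzoic acid | COc1cc(O)c(C(=O)O)c(c1C)[C@H](C)C(=O)CO
F4 | step 11 | (3R,4S)-3,8-dihydroxy-3-(hydroxymethyl)-6-methoxy-4,5-dimethylisochroman-1-one | COc1cc(O)c2c(c1C)[C@H](C)[C@](O)(CO)OC2=O
F5 | step 11 | [(3R,4S)-3,8-dihydroxy-6-methoxy-4,5-dimethyl-1-oxoisochroman-3-yl]methyl but-2-ynoate | COc1cc(O)c2c(c1C)[C@H](C)[C@](O)(COC(=O)C#CC)OC2=O
F6 | step 11 | 3,8-bis(trimethylsilyl) ether of F5 | COc1cc(O[Si](C)(C)C)c2c(c1C)[C@H](C)[C@](O[Si](C)(C)C)(COC(=O)C#CC)OC2=O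
F7 | step 11 | cyclohexa-1,4-diene adduct of F6 and 15 (ring C3/C6 epimer mixture) | COc1cc(O[Si](C)(C)C)c2c(c1C)[C@H](C)[C@](O[Si](C)(C)C)(COC(=O)C3=C(C)C(C)C(O[Si](C)(C)C)=CC3(OC)O[Si](C)(C)C)OC2=O
F8 | step 11 | tetrakis(trimethylsilyl) ether of 25 | COc1cc(O[Si](C)(C)C)c2c(c1C)[C@H](C)[C@](O[Si](C)(C)C)(COC(=O)c3c(C)c(C)c(O[Si](C)(C)C)cc3O[Si](C)(C)C)OC2=O
F9 | step 5 | (4S)-4-(2-{[(tert-butyldimethylsilyl)oxy]methyl}-1,3-dioxolan-2-yl)pent-2-ynoic acid | OC(=O)C#C[C@H](C)C1(CO[Si](C)(C)C(C)(C)C)OCCO1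
F10 | step 8 | lithium (1E,3Z)-1-methoxy-3-(trimethylsilyloxy)penta-1,3-dien-1-olate | C/C=C(\O[Si](C)(C)C)/C=C(/OC)O[Li]
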